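Readings and results come from a simulation with constants of no real substance; scatter was added.

Amounts come first. A starting complex must take up 3 incoming ligands to become complex with three exchanged, so the quantity to hold is the ligand per complex, the charge of incoming ligand over the charge of starting complex. It is 4.40 in theta, 2.20 in beta and 1.10 in gamma.

| setting | north | south-west | north-east | theta | beta | gamma |
|---|---|---|---|---|---|---|
| starting complex | 2.6 mM | 5.1 mM | 7.7 mM | 2.5 mM | 5.0 mM | 10 mM |
| incoming ligand | 11 mM (fed, over 2.5 min) | 11 mM (fed, over 2.5 min) | 11 mM (fed, over 2.5 min) | 11.0 mM (fed, over 2.5 min) | 11.0 mM (fed, over 2.5 min) | 11.0 mM (fed, over 2.5 min) |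
| leaving ligand | 5 mM | 5 mM | 5 mM | 5.00 mM | 5.00 mM | 5.00 mM |
| remark | run made earlier; the fed solution adds 1.0 times the starting volume | run made earlier; the fed solution adds 1.0 times the starting volume | run made earlier; the fed solution adds 1.0 times the starting volume | the fed solution adds 1.0 times the starting volume | the fed solution adds 1.0 times the starting volume | the fed solution adds 1.0 times the starting volume |
| time |  |  |  | 5.0 min | 5.0 min | 5.0 min |

| run | time / min | complex with three exchanged / % |
|---|---|---|
| north | 0.417 | 0 |
| north | 0.833 | 0 |
| north | 1.33 | 0 |
| north | 2.50 | 9.5 |
| north | 5.00 | 28.9 |
| south-west | 0.417 | 0 |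
| south-west | 0.833 | 0 |
| south-west | 1.33 | 0.7 |
| south-west | 2.50 | 7.4 |
| south-west | 5.00 | 21.8 |
| north-east | 0.417 | 0.9 |
| north-east | 1.33 | 0.8 |
| north-east | 2.50 | 6.4 |
| north-east | 4.00 | 10.5 |
| north-east | 5.00 | 11.9 |

(scatter of a reading: 1 percentage point)

- [complex with three exchanged] at the end for theta, beta, gamma, in this order
- how that number moves from the first to the last of them (falls all the way / rises, then falls / falls, then rises / rises all the way / hardly changes)

- every charge counts on the volume at the start, and the solution that is fed holds the whole dose
- "hardly changes" means that all values lie within two and a half points (for a concentration: within two and a half percent of the largest)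

Two extreme flasks bound the row. With ligand in plenty, the percentage in gamma stays at the 28.9% of the north run and the amount follows the charge, so after the feed has diluted the flask, c(complex with three exchanged) in gamma is 1.44 mM. With incoming ligand as the limiting reagent and every ligand stacked 3 to a complex, the same concentration is 1.83 mM.

The real flask lies below both. The runs at 4.23, 2.16 and 1.43 ligands per complex read 28.9%, 21.8% and 11.9% at 5.00 min, so the percentage falls as the ligand per complex falls.

Theta and beta stand close to the north and south-west runs in ligand per complex, so their percentages carry over and give 0.361 mM and 0.545 mM. Gamma lies beyond the runs, and a straight line through the last two readings against ligand per complex gives 7.43%, which is 0.372 mM.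

The forecast gives 0.37 mM, 0.55 mM and 0.33 mM, with the shape rises, then falls, and adds “The gamma value is an extrapolation.” Its gamma value is lower than the straight line gives.

The flask gives 0.374 mM, 0.527 mM and 0.393 mM, with the shape rises, then falls.

    starting complex + incoming ligand → leaving ligand + complex with one exchanged (k = 1.90 /M/s)
    complex with one exchanged + incoming ligand → leaving ligand + complex with two exchanged (k = 5.70 /M/s)
    complex with two exchanged + incoming ligand → leaving ligand + complex with three exchanged (k = 3.10 /M/s)
    complex with three exchanged + incoming ligand → leaving ligand + complex with four exchanged (k = 1.60 /M/s)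
    starting complex + complex with three exchanged → side product (k = 1.20 /M/s)
    2 starting complex → homo dimer (k = 3.90 × 10⁻⁴ /M/s)

At the end of theta, complex with three exchanged is used by incoming ligand 17 times as fast as by starting complex, and theta, at 4.40 ligands per complex, holds 20.1% of the complex charged as complex with four exchanged beside 3.41% as side product, which counts as two in these percentages. Gamma, at 1.10 ligands per complex, has 5.2% of its incoming ligand left and holds 7.48% as side product beside 1.96% as complex with four exchanged.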